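The amounts looked unrelated, 17 mM of J in ochre and 26 mM in teal, each with 0.90 equiv of X, yet G climbed on a nearly straight line over the early readings of both runs.

| flask | J | X | temperature | remark | time |
|---|---|---|---|---|---|
| ochre | 17 mM | 0.90 equiv | −6 °C | run made earlier |  |
| teal | 26 mM | 0.90 equiv | 35 °C | run made earlier |  |
| eta | 12 mM | 0.900 equiv | 50 °C |  | 25 min |
| delta | 12 mM | 0.900 equiv | −25 °C |  | 25 min |
| beta | 12 mM | 0.900 equiv | 0 °C |  | 25 min |
| alpha | 12 mM | 0.900 equiv | 25 °C |  | 25 min |

| run | time / min | G / % | J / % |
|---|---|---|---|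
| ochre | 20.0 | 5.6 | 90.9 |
| ochre | 50.0 | 15.1 | 75.6 |
| ochre | 90.0 | 24.2 | 61.3 |
| ochre | 240 | 30.2 | 53.8 |
| teal | 8.00 | 8.4 | 90.0 |
| teal | 15.0 | 16.4 | 80.5 |
| teal | 25.0 | 27.2 | 68.1 |
| teal | 30.0 | 32.3 | 62.2 |

(each reading ± 0.3 percentage points)

- X is a solid; its amount is given per volume of the solution
- at the start none of X is in solution

* which flask leads in amount of G, in percent of the J charged ("all alike" within 1.5 percentage points) (eta / delta / beta / alpha / all alike)
* how much G is there at the end, in percent of the J charged: eta
* how much G is there at the end, in percent of the J charged: delta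
* how much G is there at the end, in percent of the J charged: beta
* how much G is there at the end, in percent of the J charged: alpha

So I froze that slope as a bench rule, measured as a fraction of the charged J per minute, and assumed that the size of the charge dropped out. Ochre at −6 °C gave 0.00302 min⁻¹ up to 50.0 min, and teal at 35 °C gave 0.0108 min⁻¹ up to 30.0 min. These readings gave 22.4 K as the doubling interval, the warming that doubles the slope of G. Carried from teal over 25 min, the line gave 4.19% in delta, 9.09% in beta, 19.7% in alpha and 42.9% in eta.

The line had a border. Ochre had lost 46.2% of its J by 240 min, and its loss had slowed after 90.0 min. That reading is 1.95 X charged per J lost, so X looked like the limiting reagent. Teal's share of G in the J lost was 0.854, and I multiplied it by ochre's loss for an estimated ceiling on G of 39.5%. Eta's line reached that ceiling at 23.0 min, sooner than the asked time, so I replaced its 42.9% with the ceiling. Alpha's line needed 50.0 min, longer than the asked time, so alpha stayed on the line, lower than eta's ceiling, and I picked eta.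

The forecast also chose eta, with 36% in eta, below my ceiling, then 21% in alpha, 9.8% in beta and 3.4% in delta, reasoning that “J falls almost linearly, which suggests X dissolution limits the rate”.

The flasks gave 34.3% in eta, 25.2% in alpha, 10.3% in beta and 2.16% in delta, so eta led.

    J + D → G (k = 0.432 M⁻¹ s⁻¹, Ea = 41.0 kJ mol⁻¹)
    J + 2 D → Q (k = 58.0 M⁻² s⁻¹, Ea = 37.0 kJ mol⁻¹)
    X ⇌ D, rate k3*(cs3 - [D]) while solid is left; crystals form when [D] > cs3 (solubility = 4.70 mM, k = 0.00273 s⁻¹)
    2 D → E (k = 3.48 M⁻¹ s⁻¹, Ea = 58.0 kJ mol⁻¹)
    (constants at 50 °C)

From beta to alpha, G at the asked time doubled every 19.4 K, against the 22.4 K read from the earlier runs. From delta to beta it doubled every 11.1 K, and delta ended below its line of 4.19%. Delta repeated at 0 °C had a line value of 9.09%. That neighbour gave 10.3% of G, with 84% of its J still there.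

The data are simulated for an exercise, noise included.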